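**Retrosynthetic overview**
1. Endgame: acid cleavage of seven MOM ethers (29 from 28). The enone arm on ring C is made late from the ring-C methyl ketone by kinetic aldol addition to 2,4-bis(methoxymethoxy)benzaldehyde and dehydration.
2. Key disconnection: the bond between the aroyl carbonyl carbon (on prenylated ring A) and C-1 of cyclohexene ring B. It is made by nickel-mediated decarboxylative cross-electrophile coupling of the C-1 N-hydroxyphthalimide ester 21 with the ring-A S-2-pyridyl thioester 7.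
3. Enabling feature: C-1 of ring B lies between allylic C-2, whose 2,6-dioxygenated aryl ring C stands pseudoaxial, and C-6, whose 4-oxygenated phenyl ring E is equatorial. A planar radical at C-1 is therefore acylated anti to ring C, which gives the 1,2-trans/1,6-cis pattern (the C-1 epimer of a chalcone Diels–Alder adduct).
4. The carboxyl carbon on C-1 is absent from the target. It activates the dienophile, carries the oxazolidinone auxiliary that steers the endo Diels–Alder reaction (sets C-2 and C-6), and leaves as CO2 in the key step.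
5. Ring order: all arenes are bought. Ring B is the only ring formed (step 11), from dienyl arene 13 (from 2',4'-dihydroxyacetophenone) and cinnamoyl imide 17; ring A comes from resorcinol by two directed metalations.

Key step: step 14

Remark: ring B of the SMILES is read as (1S,2S,6S), i.e. the aroyl group on C-1 is trans to ring C on C-2 and cis to ring E on C-6; 4-(methoxymethoxy)benzaldehyde is taken as a purchasable compound. Ring B numbering: C-1 bears the aroyl group, C-2 ring C, C-3=C-4 the double bond (methyl on C-4), C-6 ring E; ring D is the 2,4-dioxygenated phenyl of the enone.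

**Route**

Step 1
Reactants: 1 resorcinol
Product: 2 1,3-bis(methoxymethoxy)benzene
Conditions: NaH, MOMCl, DMF, 0 °C to rt
Reagents that add atoms: chloromethyl methyl ether (MOMCl), COCCl
Why: Williamson-type O-alkylation of the bis-phenoxide gives the bis-acetal, whose two OMOM groups later direct both metalations of ring A.

Step 2
Reactants: 2 1,3-bis(methoxymethoxy)benzene
Product: 4 1,3-bis(methoxymethoxy)-2-(3-methylbut-2-en-1-yl)benzene, via aryllithium 3 (not isolated)
Conditions: n-BuLi, THF, 0 °C to rt; CuI (10 mol%), prenyl bromide, −78 °C to rt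
Reagents that add atoms: 1-bromo-3-methylbut-2-ene (prenyl bromide), CC(C)=CCBr
Why: Directed ortho-metalation occurs at C-2 between the two OMOM groups, and copper-assisted SN2 allylation of the aryllithium installs the linear prenyl group.

Step 3
Reactants: 4 1,3-bis(methoxymethoxy)-2-(3-methylbut-2-en-1-yl)benzene
Product: 6 2,4-bis(methoxymethoxy)-3-(3-methylbut-2-en-1-yl)benzoic acid, via aryllithium 5 (not isolated)
Conditions: sec-BuLi, TMEDA, THF, −78 °C; CO2; aq. HCl to pH 4, 0 °C
Reagents that add atoms: carbon dioxide, O=C=O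
Why: A second directed ortho-metalation, now at the only ring position ortho to an OMOM group, followed by carboxylation of the aryllithium should give the benzoic acid with the 2,4-dioxygenated 3-prenyl pattern of ring A.

Step 4
Reactants: 6 2,4-bis(methoxymethoxy)-3-(3-methylbut-2-en-1-yl)benzoic acid
Product: 7 S-(pyridin-2-yl) 2,4-bis(methoxymethoxy)-3-(3-methylbut-2-en-1-yl)benzenecarbothioate
Conditions: 2,2'-dipyridyl disulfide, PPh3, MeCN, rt
Reagents that add atoms: 2,2'-dipyridyl disulfide, c1ccc(SSc2ccccn2)nc1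
Why: Phosphine–disulfide redox condensation converts the acid under neutral conditions into the S-2-pyridyl thioester, the acyl partner that adds readily to zerovalent nickel.

Step 5
Reactants: 8 1-(2,4-dihydroxyphenyl)ethan-1-one
Product: 9 1-(2,4-dihydroxy-3-iodophenyl)ethan-1-one
Conditions: I2, HIO3, EtOH/H2O, rt
Reagents that add atoms: iodine, II; iodic acid, OI(=O)=O
Why: Electrophilic aromatic iodination should take place at C-3, the position activated by both hydroxyl groups, and iodic acid reoxidises iodide so that all iodine is used.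

Step 6
Reactants: 9 1-(2,4-dihydroxy-3-iodophenyl)ethan-1-one
Product: 10 1-[3-iodo-2,4-bis(methoxymethoxy)phenyl]ethan-1-one
Conditions: NaH (2.2 equiv), MOMCl, DMF, 0 °C to rt
Reagents that add atoms: chloromethyl methyl ether (MOMCl), COCCl
Why: Williamson-type O-alkylation of both phenoxides protects ring C as the bis-MOM ether, which should survive the basic, Lewis acidic and reductive steps ahead.

Step 7
Reactants: 10 1-[3-iodo-2,4-bis(methoxymethoxy)phenyl]ethan-1-one
Product: 11 1-{3-[(E)-3-hydroxy-3-methylbut-1-en-1-yl]-2,4-bis(methoxymethoxy)phenyl}ethan-1-one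
Conditions: 2-methylbut-3-en-2-ol, Pd(OAc)2 (5 mol%), P(o-tol)3 (10 mol%), Et3N, DMF, 100 °C
Reagents that add atoms: 2-methylbut-3-en-2-ol, CC(C)(O)C=C
Why: Heck reaction of the aryl iodide with the terminal alkene gives the styrenyl tertiary alcohol, the syn-insertion/syn-β-hydride elimination sequence fixing the E geometry.

Step 8
Reactants: 11 1-{3-[(E)-3-hydroxy-3-methylbut-1-en-1-yl]-2,4-bis(methoxymethoxy)phenyl}ethan-1-one
Product: 13 1-{2,4-bis(methoxymethoxy)-3-[(E)-3-methylbuta-1,3-dien-1-yl]phenyl}ethan-1-one, via allylic mesylate 12 (not isolated)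
Conditions: MsCl, Et3N, CH2Cl2, 0 °C to rt
Reagents that add atoms: none
Why: Mesylation of the tertiary allylic alcohol and E1-type elimination through the allylic cation should give the conjugated 1-aryl-3-methylbuta-1,3-diene without touching the E geometry.

Step 9
Reactants: 14 4-(methoxymethoxy)benzaldehyde
Product: 15 (E)-3-[4-(methoxymethoxy)phenyl]prop-2-enoic acid
Conditions: malonic acid, pyridine, piperidine (cat.), 90 °C
Reagents that add atoms: malonic acid, OC(=O)CC(=O)O
Why: Knoevenagel condensation in the Doebner modification, with decarboxylation, gives the (E)-cinnamic acid under basic conditions that leave the MOM ether intact.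

Step 10
Reactants: 15 (E)-3-[4-(methoxymethoxy)phenyl]prop-2-enoic acid
Product: 17 (S)-4-benzyl-3-{(E)-3-[4-(methoxymethoxy)phenyl]prop-2-enoyl}oxazolidin-2-one, via mixed pivalic anhydride 16 (not isolated)
Conditions: PivCl, Et3N, THF, −20 °C; (S)-4-benzyloxazolidin-2-one, LiCl, rt
Reagents that add atoms: (S)-4-benzyloxazolidin-2-one, O=C1N[C@@H](Cc2ccccc2)CO1
Why: N-Acylation of the oxazolidinone by the mixed anhydride attaches the chiral auxiliary without isomerising the (E)-alkene.

Step 11
Reactants: 13 1-{2,4-bis(methoxymethoxy)-3-[(E)-3-methylbuta-1,3-dien-1-yl]phenyl}ethan-1-one; 17 (S)-4-benzyl-3-{(E)-3-[4-(methoxymethoxy)phenyl]prop-2-enoyl}oxazolidin-2-one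
Product: 18 (S)-3-{(1R,2S,6S)-2-[3-acetyl-2,6-bis(methoxymethoxy)phenyl]-6-[4-(methoxymethoxy)phenyl]-4-methylcyclohex-3-ene-1-carbonyl}-4-benzyloxazolidin-2-one
Conditions: Et2AlCl (2.5 equiv), CH2Cl2, −78 to −20 °C
Reagents that add atoms: none
Why: In this auxiliary-controlled, Lewis acid-promoted Diels–Alder reaction Et2AlCl chelates the two imide carbonyls, the 1-aryl and 3-methyl groups of the diene both place the carbonyl-bearing carbon next to the aryl-bearing terminus, and endo addition to the face opposite the benzyl group should set C-2 (S) and C-6 (S) of ring B with rings C and E trans, the C-1 centre (R) being only a relay.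

Step 12
Reactants: 18 Diels–Alder imide
Product: 20 (1R,2S,6S)-2-[3-acetyl-2,6-bis(methoxymethoxy)phenyl]-6-[4-(methoxymethoxy)phenyl]-4-methylcyclohex-3-ene-1-carboxylic acid, via peroxy acid 19 (not isolated)
Conditions: LiOH, H2O2, THF/H2O, 0 °C; Na2SO3; aq. HCl to pH 4
Reagents that add atoms: hydrogen peroxide, OO
Why: Peroxide-assisted imide hydrolysis, in which lithium hydroperoxide attacks the exocyclic carbonyl selectively and sulfite reduces the peroxy acid, frees the acid and returns the auxiliary.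

Step 13
Reactants: 20 ring-B carboxylic acid
Product: 21 1,3-dioxoisoindolin-2-yl (1R,2S,6S)-2-[3-acetyl-2,6-bis(methoxymethoxy)phenyl]-6-[4-(methoxymethoxy)phenyl]-4-methylcyclohex-3-ene-1-carboxylate
Conditions: N-hydroxyphthalimide, DIC, DMAP (cat.), CH2Cl2, rt
Reagents that add atoms: N-hydroxyphthalimide, ON1C(=O)c2ccccc2C1=O
Why: Carbodiimide esterification gives the redox-active ester, and any epimerisation at C-1 is without consequence because this centre is erased in the next step.

Step 14
Reactants: 21 ring-B N-hydroxyphthalimide ester; 7 ring-A S-2-pyridyl thioester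
Product: 22 {(1S,2S,6S)-2-[3-acetyl-2,6-bis(methoxymethoxy)phenyl]-6-[4-(methoxymethoxy)phenyl]-4-methylcyclohex-3-en-1-yl}[2,4-bis(methoxymethoxy)-3-(3-methylbut-2-en-1-yl)phenyl]methanone
Conditions: NiBr2(MeOCH2CH2OMe) (10 mol%), 4,4'-di-tert-butyl-2,2'-bipyridine (12 mol%), Zn powder (2.5 equiv), DMA/THF, 0 °C to rt
Reagents that add atoms: none
Why: Zerovalent nickel inserts into the C(acyl)–S bond of 7 while single-electron reduction of 21 releases CO2 and phthalimide anion and leaves a secondary radical at C-1 of ring B; the radical is captured by the aroylnickel species and the ketone forms by reductive elimination from trivalent nickel, zinc closing the cycle. The closest known reaction type is the nickel-catalysed reductive cross-electrophile coupling of secondary alkyl N-hydroxyphthalimide esters with S-2-pyridyl thioesters to give ketones. No ring is closed. The C-1 stereocentre is reset at the planar radical: ring C on C-2, flanked by the trigonal C-1 and C-3 and carrying two ortho OMOM groups, should stand pseudoaxial and shield its face while ring E on C-6 is equatorial, so the bulky acylnickel should add anti to ring C and place the aroyl group trans to ring C and cis to ring E (1S), the opposite of the Diels–Alder configuration in 20. The step needs cross-coupling over homo-coupling and capture at nickel faster than hydrogen abstraction; the chelating 2-pyridylthio group makes the thioester the partner that adds to zerovalent nickel, and the NHP ester is the only radical source.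

Step 15
Reactants: 23 2,4-dihydroxybenzaldehyde
Product: 24 2,4-bis(methoxymethoxy)benzaldehyde
Conditions: NaH (2.2 equiv), MOMCl, DMF, 0 °C to rt
Reagents that add atoms: chloromethyl methyl ether (MOMCl), COCCl
Why: Williamson-type O-alkylation of both phenoxides, the chelated 2-hydroxyl included, gives the ring-D aldehyde in protected form.

Step 16
Reactants: 22 ring-A/ring-B ketone; 24 2,4-bis(methoxymethoxy)benzaldehyde
Product: 26 {(1S,2S,6S)-2-[3-{3-[2,4-bis(methoxymethoxy)phenyl]-3-hydroxypropanoyl}-2,6-bis(methoxymethoxy)phenyl]-6-[4-(methoxymethoxy)phenyl]-4-methylcyclohex-3-en-1-yl}[2,4-bis(methoxymethoxy)-3-(3-methylbut-2-en-1-yl)phenyl]methanone (both carbinol epimers), via lithium enolate 25 (not isolated)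
Conditions: LiN(SiMe3)2 (1.1 equiv), THF, −78 °C; 24; aq. NH4Cl
Reagents that add atoms: none
Why: LiN(SiMe3)2 at −78 °C should deprotonate the unhindered methyl ketone kinetically and not the neopentyl-like C-1 methine of the other ketone, so the aldol addition extends only the ring-C acyl group and leaves the C-1 stereocentre untouched (the new carbinol centre is unselective and is removed in step 17).

Step 17
Reactants: 26 β-hydroxy ketone
Product: 28 {(1S,2S,6S)-2-[3-{(E)-3-[2,4-bis(methoxymethoxy)phenyl]prop-2-enoyl}-2,6-bis(methoxymethoxy)phenyl]-6-[4-(methoxymethoxy)phenyl]-4-methylcyclohex-3-en-1-yl}[2,4-bis(methoxymethoxy)-3-(3-methylbut-2-en-1-yl)phenyl]methanone, via benzylic mesylate 27 (not isolated)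
Conditions: MsCl, Et3N (4 equiv), CH2Cl2, 0 °C to rt
Reagents that add atoms: none
Why: Mesylation of the benzylic β-hydroxy ketone and E1cB elimination with Et3N should give the thermodynamically favoured (E)-enone under conditions too weakly basic to enolise the ketone at C-1.

Step 18
Reactants: 28 heptakis-MOM ether
Product: 29 {(1S,2S,6S)-2-[3-{(E)-3-(2,4-dihydroxyphenyl)prop-2-enoyl}-2,6-dihydroxyphenyl]-6-(4-hydroxyphenyl)-4-methylcyclohex-3-en-1-yl}[2,4-dihydroxy-3-(3-methylbut-2-en-1-yl)phenyl]methanone (CNP0218862.3)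
Conditions: 3 M HCl, MeOH/THF, rt
Reagents that add atoms: none
Why: Acid-catalysed transacetalisation to methanol should cleave all seven MOM ethers at room temperature, conditions under which prenylated 2'-hydroxychalcones are normally released intact.

**Compound list**
1 | resorcinol (benzene-1,3-diol) | Oc1cccc(O)c1 | starting material
2 | 1,3-bis(methoxymethoxy)benzene | COCOc1cccc(OCOC)c1 | intermediate
3 | 2-lithio-1,3-bis(methoxymethoxy)benzene | [Li]c1c(OCOC)cccc1OCOC | intermediate
4 | 1,3-bis(methoxymethoxy)-2-(3-methylbut-2-en-1-yl)benzene | CC(C)=CCc1c(OCOC)cccc1OCOC | intermediate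
5 | [2,4-bis(methoxymethoxy)-3-(3-methylbut-2-en-1-yl)phenyl]lithium | [Li]c1ccc(OCOC)c(CC=C(C)C)c1OCOC | intermediate
6 | 2,4-bis(methoxymethoxy)-3-(3-methylbut-2-en-1-yl)benzoic acid | OC(=O)c1ccc(OCOC)c(CC=C(C)C)c1OCOC | intermediate
7 | S-(pyridin-2-yl) 2,4-bis(methoxymethoxy)-3-(3-methylbut-2-en-1-yl)benzenecarbothioate | O=C(Sc1ccccn1)c1ccc(OCOC)c(CC=C(C)C)c1OCOC | intermediate
8 | 1-(2,4-dihydroxyphenyl)ethan-1-one | CC(=O)c1ccc(O)cc1O | starting material
9 | 1-(2,4-dihydroxy-3-iodophenyl)ethan-1-one | CC(=O)c1ccc(O)c(I)c1O | intermediate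
10 | 1-[3-iodo-2,4-bis(methoxymethoxy)phenyl]ethan-1-one | CC(=O)c1ccc(OCOC)c(I)c1OCOC | intermediate
11 | 1-{3-[(E)-3-hydroxy-3-methylbut-1-en-1-yl]-2,4-bis(methoxymethoxy)phenyl}ethan-1-one | CC(=O)c1ccc(OCOC)c(/C=C/C(C)(C)O)c1OCOC | intermediate
12 | (E)-4-[3-acetyl-2,6-bis(methoxymethoxy)phenyl]-2-methylbut-3-en-2-yl methanesulfonate | CC(=O)c1ccc(OCOC)c(/C=C/C(C)(C)OS(C)(=O)=O)c1OCOC | intermediate
13 | 1-{2,4-bis(methoxymethoxy)-3-[(E)-3-methylbuta-1,3-dien-1-yl]phenyl}ethan-1-one | CC(=O)c1ccc(OCOC)c(/C=C/C(C)=C)c1OCOC | intermediate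
14 | 4-(methoxymethoxy)benzaldehyde | COCOc1ccc(C=O)cc1 | starting material
15 | (E)-3-[4-(methoxymethoxy)phenyl]prop-2-enoic acid | OC(=O)/C=C/c1ccc(OCOC)cc1 | intermediate
16 | (E)-3-[4-(methoxymethoxy)phenyl]prop-2-enoic pivalic anhydride | CC(C)(C)C(=O)OC(=O)/C=C/c1ccc(OCOC)cc1 | intermediate
17 | (S)-4-benzyl-3-{(E)-3-[4-(methoxymethoxy)phenyl]prop-2-enoyl}oxazolidin-2-one | O=C(/C=C/c1ccc(OCOC)cc1)N1[C@@H](Cc2ccccc2)COC1=O | intermediate
18 | (S)-3-{(1R,2S,6S)-2-[3-acetyl-2,6-bis(methoxymethoxy)phenyl]-6-[4-(methoxymethoxy)phenyl]-4-methylcyclohex-3-ene-1-carbonyl}-4-benzyloxazolidin-2-one | O=C([C@H]1[C@@H](c2c(OCOC)ccc(C(C)=O)c2OCOC)C=C(C)C[C@@H]1c1ccc(OCOC)cc1)N1[C@@H](Cc2ccccc2)COC1=O | intermediate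
19 | (1R,2S,6S)-2-[3-acetyl-2,6-bis(methoxymethoxy)phenyl]-6-[4-(methoxymethoxy)phenyl]-4-methylcyclohex-3-ene-1-carboperoxoic acid | OOC(=O)[C@H]1[C@@H](c2c(OCOC)ccc(C(C)=O)c2OCOC)C=C(C)C[C@@H]1c1ccc(OCOC)cc1 | intermediate
20 | (1R,2S,6S)-2-[3-acetyl-2,6-bis(methoxymethoxy)phenyl]-6-[4-(methoxymethoxy)phenyl]-4-methylcyclohex-3-ene-1-carboxylic acid | OC(=O)[C@H]1[C@@H](c2c(OCOC)ccc(C(C)=O)c2OCOC)C=C(C)C[C@@H]1c1ccc(OCOC)cc1 | intermediate
21 | 1,3-dioxoisoindolin-2-yl (1R,2S,6S)-2-[3-acetyl-2,6-bis(methoxymethoxy)phenyl]-6-[4-(methoxymethoxy)phenyl]-4-methylcyclohex-3-ene-1-carboxylate | O=C(ON1C(=O)c2ccccc2C1=O)[C@H]1[C@@H](c2c(OCOC)ccc(C(C)=O)c2OCOC)C=C(C)C[C@@H]1c1ccc(OCOC)cc1 | intermediate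
22 | {(1S,2S,6S)-2-[3-acetyl-2,6-bis(methoxymethoxy)phenyl]-6-[4-(methoxymethoxy)phenyl]-4-methylcyclohex-3-en-1-yl}[2,4-bis(methoxymethoxy)-3-(3-methylbut-2-en-1-yl)phenyl]methanone | CC(C)=CCc1c(OCOC)ccc(C(=O)[C@@H]2[C@@H](c3c(OCOC)ccc(C(C)=O)c3OCOC)C=C(C)C[C@@H]2c2ccc(OCOC)cc2)c1OCOC | intermediate
23 | 2,4-dihydroxybenzaldehyde | O=Cc1ccc(O)cc1O | starting material
24 | 2,4-bis(methoxymethoxy)benzaldehyde | COCOc1ccc(C=O)c(OCOC)c1 | intermediate
25 | lithium enolate of 22 at the ring-C acetyl group (C(=CH2)OLi) | CC(C)=CCc1c(OCOC)ccc(C(=O)[C@@H]2[C@@H](c3c(OCOC)ccc(C(=C)O[Li])c3OCOC)C=C(C)C[C@@H]2c2ccc(OCOC)cc2)c1OCOC | intermediate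
26 | {(1S,2S,6S)-2-[3-{3-[2,4-bis(methoxymethoxy)phenyl]-3-hydroxypropanoyl}-2,6-bis(methoxymethoxy)phenyl]-6-[4-(methoxymethoxy)phenyl]-4-methylcyclohex-3-en-1-yl}[2,4-bis(methoxymethoxy)-3-(3-methylbut-2-en-1-yl)phenyl]methanone (carbinol centre undefined) | CC(C)=CCc1c(OCOC)ccc(C(=O)[C@@H]2[C@@H](c3c(OCOC)ccc(C(=O)CC(O)c4ccc(OCOC)cc4OCOC)c3OCOC)C=C(C)C[C@@H]2c2ccc(OCOC)cc2)c1OCOC | intermediate
27 | methanesulfonate of 26 at the benzylic carbinol | CC(C)=CCc1c(OCOC)ccc(C(=O)[C@@H]2[C@@H](c3c(OCOC)ccc(C(=O)CC(OS(C)(=O)=O)c4ccc(OCOC)cc4OCOC)c3OCOC)C=C(C)C[C@@H]2c2ccc(OCOC)cc2)c1OCOC | intermediate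
28 | {(1S,2S,6S)-2-[3-{(E)-3-[2,4-bis(methoxymethoxy)phenyl]prop-2-enoyl}-2,6-bis(methoxymethoxy)phenyl]-6-[4-(methoxymethoxy)phenyl]-4-methylcyclohex-3-en-1-yl}[2,4-bis(methoxymethoxy)-3-(3-methylbut-2-en-1-yl)phenyl]methanone | CC(C)=CCc1c(OCOC)ccc(C(=O)[C@@H]2[C@@H](c3c(OCOC)ccc(C(=O)/C=C/c4ccc(OCOC)cc4OCOC)c3OCOC)C=C(C)C[C@@H]2c2ccc(OCOC)cc2)c1OCOC | intermediate
29 | {(1S,2S,6S)-2-[3-{(E)-3-(2,4-dihydroxyphenyl)prop-2-enoyl}-2,6-dihydroxyphenyl]-6-(4-hydroxyphenyl)-4-methylcyclohex-3-en-1-yl}[2,4-dihydroxy-3-(3-methylbut-2-en-1-yl)phenyl]methanone | CC(C)=CCc1c(O)ccc(C(=O)[C@@H]2[C@@H](c3c(O)ccc(C(=O)/C=C/c4ccc(O)cc4O)c3O)C=C(C)C[C@@H]2c2ccc(O)cc2)c1O | target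

**Step count and risks**
Total step count: 18. Longest linear sequence: 11 steps (5, 6, 7, 8, 11, 12, 13, 14, 16, 17, 18).

Most likely to fail:

1. Step 14 (key step). The C-1 radical is flanked by two aryl-bearing carbons, so capture by the aroylnickel species may be slow and lose to hydrogen abstraction or dimerisation, or the facial selectivity at the radical may be poor. The fallback replaces the metal-mediated cross-electrophile coupling by a carbene-catalysed radical–radical coupling with an aldehyde partner. It sets out from 4: lithiation as in step 3 (aryllithium 5) and quenching with DMF instead of CO2 should give 2,4-bis(methoxymethoxy)-3-(3-methylbut-2-en-1-yl)benzaldehyde F1. F1 and ester 21 are then combined with a thiazolium carbene precatalyst and catalytic Cs2CO3 in DMSO at 60 °C; the deprotonated Breslow intermediate reduces 21, and the persistent, bulky ketyl radical should couple with the C-1 radical anti to ring C. The fallback comes back to the route at ketone 22.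

2. Step 11. Et2AlCl may strip MOM groups or polymerise the electron-rich diene, and the endo or facial selectivity may be eroded with this hindered 1-aryl diene. The fallback forms ring B by the chelation-based chalcone cycloaddition instead. It sets out from 14 and 13: Claisen–Schmidt condensation of 14 with 1-(2-hydroxyphenyl)ethan-1-one (KOH, EtOH) should give (E)-1-(2-hydroxyphenyl)-3-[4-(methoxymethoxy)phenyl]prop-2-en-1-one F2. B(OPh)3 and the antipode of VANOL that leads to the (2S,6S) series then promote its Diels–Alder reaction with 13 to the endo adduct [(1R,2S,6S)-2-[3-acetyl-2,6-bis(methoxymethoxy)phenyl]-6-[4-(methoxymethoxy)phenyl]-4-methylcyclohex-3-en-1-yl](2-hydroxyphenyl)methanone F3, which is separated from the exo isomer. Dakin oxidation (H2O2, NaOH, THF/H2O) moves the 2-hydroxyphenyl group to oxygen, and the resulting 2-hydroxyphenyl ester of acid 20 F4 is saponified in the same flask. The fallback comes back to the route at acid 20.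

3. Step 18. Brønsted acid may cyclise the prenyl group or the ring-B double bond onto the freed phenols, close the 2'-hydroxychalcone to a flavanone, or epimerise C-1 by enolisation. The fallback exchanges the MOM ethers for silyl ethers without protic acid. It sets out from 28: Et3SiOTf and 2,2'-bipyridyl in CH2Cl2 at 0 °C should convert the seven aryl MOM ethers into the heptakis(triethylsilyl) ether of 29 F5, and buffered fluoride (HF·pyridine, THF, 0 °C) then releases the phenols. The fallback comes back to the route at target 29.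

Further compounds
F1 | step 14 | 2,4-bis(methoxymethoxy)-3-(3-methylbut-2-en-1-yl)benzaldehyde | COCOc1ccc(C=O)c(OCOC)c1CC=C(C)C
F2 | step 11 | (E)-1-(2-hydroxyphenyl)-3-[4-(methoxymethoxy)phenyl]prop-2-en-1-one | O=C(/C=C/c1ccc(OCOC)cc1)c1ccccc1O
F3 | step 11 | [(1R,2S,6S)-2-[3-acetyl-2,6-bis(methoxymethoxy)phenyl]-6-[4-(methoxymethoxy)phenyl]-4-methylcyclohex-3-en-1-yl](2-hydroxyphenyl)methanone | O=C(c1ccccc1O)[C@H]1[C@@H](c2c(OCOC)ccc(C(C)=O)c2OCOC)C=C(C)C[C@@H]1c1ccc(OCOC)cc1
F4 | step 11 | 2-hydroxyphenyl (1R,2S,6S)-2-[3-acetyl-2,6-bis(methoxymethoxy)phenyl]-6-[4-(methoxymethoxy)phenyl]-4-methylcyclohex-3-ene-1-carboxylate | O=C(Oc1ccccc1O)[C@H]1[C@@H](c2c(OCOC)ccc(C(C)=O)c2OCOC)C=C(C)C[C@@H]1c1ccc(OCOC)cc1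
F5 | step 18 | heptakis(triethylsilyl) ether of 29 | CC(C)=CCc1c(O[Si](CC)(CC)CC)ccc(C(=O)[C@@H]2[C@@H](c3c(O[Si](CC)(CC)CC)ccc(C(=O)/C=C/c4ccc(O[Si](CC)(CC)CC)cc4O[Si](CC)(CC)CC)c3O[Si](CC)(CC)CC)C=C(C)C[C@@H]2c2ccc(O[Si](CC)(CC)CC)cc2)c1O[Si](CC)(CC)CC
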